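**Strategy**

Everything rests on forming ring C last, through its aryl ether bond O1–C8a. O1 sits between the stereogenic carbon C2 and C8a, a fully substituted carbon of ring A. An intramolecular palladium-catalysed etherification can therefore join the C2 hydroxyl to C8a and, since the C2–O bond is never broken, deliver the flavan with the (S) configuration that an earlier catalyst-controlled ketone reduction installed. The cyclisation substrate is an open-chain 1,3-diarylpropane: ring A carries bromine at C8a, both prenyl groups and MOM ethers on O5 and O7; C4 is a TBS-protected carbinol standing in for the ketone; C2 is the free (S)-alcohol attached to chromene ring B.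

Key step: step 10

Remark: flavanone numbering (O1, C2–C4, C4a–C8a) is used throughout, also for open-chain compounds; C4 is a temporary stereocentre erased in step 12, so 13 and 14 are racemic and 15–17 (likewise F3 and F4) are carried as pairs of C4 epimers, of which only the (4R) member is named and drawn.

**Route**

Step 1
Reactants: 1 2,4,6-trihydroxybenzaldehyde; 2 prenyl bromide (1-bromo-3-methylbut-2-ene, 2.2 equiv)
Product: 3 2,4,6-trihydroxy-3,5-bis(3-methylbut-2-en-1-yl)benzaldehyde
Conditions: KOH (10% aq), 0 °C → rt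
Reagents that add atoms: none
Why: Base-mediated C-alkylation of the ambident acylphloroglucinol phenolate, which in water reacts with the soft allylic bromide at its two equivalent free ring carbons, so only one dialkylated constitution can form and mono- or over-alkylated material is removed by chromatography.

Step 2
Reactants: 3 2,4,6-trihydroxy-3,5-bis(3-methylbut-2-en-1-yl)benzaldehyde
Product: 4 2-hydroxy-4,6-bis(methoxymethoxy)-3,5-bis(3-methylbut-2-en-1-yl)benzaldehyde
Conditions: MOMCl (2.2 equiv), i-Pr2NEt, CH2Cl2, 0 °C → rt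
Reagents that add atoms: chloromethyl methyl ether, COCCl
Why: Williamson-type O-alkylation (MOM ether formation) at the para hydroxyl and at one of the two equivalent ortho hydroxyls, the remaining ortho hydroxyl being held back by its hydrogen bond to the formyl oxygen.

Step 3
Reactants: 4 2-hydroxy-4,6-bis(methoxymethoxy)-3,5-bis(3-methylbut-2-en-1-yl)benzaldehyde
Product: 5 2-formyl-3,5-bis(methoxymethoxy)-4,6-bis(3-methylbut-2-en-1-yl)phenyl trifluoromethanesulfonate
Conditions: Tf2O, pyridine, CH2Cl2, −10 → 0 °C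
Reagents that add atoms: trifluoromethanesulfonic anhydride, O=S(=O)(OS(=O)(=O)C(F)(F)F)C(F)(F)F
Why: O-sulfonylation of the one free phenol (aryl triflate formation) turns the oxygen at the future C8a into a leaving group for palladium chemistry.

Step 4
Reactants: 5 2-formyl-3,5-bis(methoxymethoxy)-4,6-bis(3-methylbut-2-en-1-yl)phenyl trifluoromethanesulfonate
Product: 6 2-bromo-4,6-bis(methoxymethoxy)-3,5-bis(3-methylbut-2-en-1-yl)benzaldehyde
Conditions: Pd2(dba)3 (cat.), t-BuBrettPhos (cat.), KBr, KF (substoichiometric), 1,4-dioxane, 130 °C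
Reagents that add atoms: potassium bromide, [K+].[Br-]
Why: Palladium-catalysed triflate-to-bromide exchange of an aryl triflate, in which oxidative addition of the C–OTf bond to zerovalent palladium (helped by the ortho formyl group), swap of triflate for bromide and C–Br reductive elimination enforced by the very bulky biaryl phosphine should place bromine at the future C8a.

Step 5
Reactants: 7 4-hydroxyacetophenone; 8 3-chloro-3-methylbut-1-yne
Product: 9 1-{4-[(2-methylbut-3-yn-2-yl)oxy]phenyl}ethan-1-one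
Conditions: K2CO3, KI (cat.), acetone, reflux
Reagents that add atoms: none
Why: Williamson-type etherification of the phenoxide with the tertiary propargylic chloride gives the aryl 1,1-dimethylpropargyl ether needed for chromene formation.

Step 6
Reactants: 9 1-{4-[(2-methylbut-3-yn-2-yl)oxy]phenyl}ethan-1-one
Product: 11 1-(2,2-dimethyl-2H-chromen-6-yl)ethan-1-one, via ortho-allenylphenol 10 (not isolated)
Conditions: N,N-diethylaniline, 190 °C
Reagents that add atoms: none
Why: Aromatic propargyl Claisen rearrangement to the ortho-allenylphenol, followed by 1,5-hydrogen shift and oxa-6π electrocyclisation, closes the 2,2-dimethyl-2H-chromene, and the para acetyl group makes both ortho positions equivalent.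

Step 7
Reactants: 11 1-(2,2-dimethyl-2H-chromen-6-yl)ethan-1-one (1.2 equiv); 6 2-bromo-4,6-bis(methoxymethoxy)-3,5-bis(3-methylbut-2-en-1-yl)benzaldehyde
Product: 13 rac-3-[2-bromo-4,6-bis(methoxymethoxy)-3,5-bis(3-methylbut-2-en-1-yl)phenyl]-1-(2,2-dimethyl-2H-chromen-6-yl)-3-hydroxypropan-1-one, via lithium enolate 12 (not isolated)
Conditions: LiN(SiMe3)2, THF, −78 °C; then 6, −78 °C; AcOH quench at −78 °C
Reagents that add atoms: none
Why: Directed crossed aldol addition of the kinetic lithium enolate of the methyl ketone to the non-enolisable aldehyde forms the C3–C4 bond, the cold acidic quench preventing retro-aldol cleavage, and C4 arises racemic, which is harmless because it later becomes the ketone.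

Step 8
Reactants: 13 rac-3-[2-bromo-4,6-bis(methoxymethoxy)-3,5-bis(3-methylbut-2-en-1-yl)phenyl]-1-(2,2-dimethyl-2H-chromen-6-yl)-3-hydroxypropan-1-one
Product: 14 rac-3-[2-bromo-4,6-bis(methoxymethoxy)-3,5-bis(3-methylbut-2-en-1-yl)phenyl]-3-[(tert-butyldimethylsilyl)oxy]-1-(2,2-dimethyl-2H-chromen-6-yl)propan-1-one
Conditions: TBSOTf, 2,6-lutidine, CH2Cl2, −78 → −20 °C
Reagents that add atoms: tert-butyldimethylsilyl trifluoromethanesulfonate, CC(C)(C)[Si](C)(C)OS(=O)(=O)C(F)(F)F
Why: O-silylation of the hindered secondary alcohol with a silyl triflate under lutidine buffering caps O4 before any second hydroxyl exists, so no later differentiation of two carbinols is needed, and it blocks dehydration or retro-aldol of the aldol.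

Step 9
Reactants: 14 rac-3-[2-bromo-4,6-bis(methoxymethoxy)-3,5-bis(3-methylbut-2-en-1-yl)phenyl]-3-[(tert-butyldimethylsilyl)oxy]-1-(2,2-dimethyl-2H-chromen-6-yl)propan-1-one
Product: 15 (1S,3R)-3-[2-bromo-4,6-bis(methoxymethoxy)-3,5-bis(3-methylbut-2-en-1-yl)phenyl]-3-[(tert-butyldimethylsilyl)oxy]-1-(2,2-dimethyl-2H-chromen-6-yl)propan-1-ol (with its (1S,3S) epimer)
Conditions: (R)-2-methyl-CBS-oxazaborolidine (cat.), catecholborane, toluene, −78 → −40 °C; then MeOH, NaOH (1 M aq) wash
Reagents that add atoms: none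
Why: Corey–Bakshi–Shibata reduction, in which the (R)-oxazaborolidine binds the ketone with the chromenyl group as the large and the CH2 chain as the small substituent and directs hydride from coordinated catecholborane to the Re face, should set C2 as (S) under catalyst control for both C4 antipodes, while catecholborane spares the alkenes at low temperature.

Step 10
Reactants: 15 (1S,3R)-3-[2-bromo-4,6-bis(methoxymethoxy)-3,5-bis(3-methylbut-2-en-1-yl)phenyl]-3-[(tert-butyldimethylsilyl)oxy]-1-(2,2-dimethyl-2H-chromen-6-yl)propan-1-ol (with its C4 epimer)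
Product: 16 (2S,4R)-4-[(tert-butyldimethylsilyl)oxy]-2-(2,2-dimethyl-2H-chromen-6-yl)-5,7-bis(methoxymethoxy)-6,8-bis(3-methylbut-2-en-1-yl)chromane (with its C4 epimer)
Conditions: Pd(OAc)2 (cat.), rac-2-(di-tert-butylphosphino)-1,1'-binaphthyl (cat.), Cs2CO3, toluene, 80 °C
Reagents that add atoms: none
Why: Oxidative addition of the C8a–Br bond to zerovalent palladium (generated in situ from Pd(OAc)2 and the phosphine) is followed by carbonate-assisted exchange of bromide for the C2 alkoxide, and the resulting seven-membered oxapalladacycle undergoes C–O reductive elimination to give O1–C8a. The closest known reaction type is the intramolecular Buchwald–Hartwig-type etherification of aryl halides with secondary alcohols that gives chromans with retention of configuration. Ring C closes as a six-membered ring in an exo sense, the oxygen bonding to the ipso carbon of ring A. No stereocentre is created: only the O–H bond at C2 reacts, so C2 stays (S), and both C4 epimers should cyclise. Chemoselectivity is the requirement, because the palladium alkoxide could instead lose the β-hydride at C2 and reduce the aryl bromide; a hindered, strongly donating di-tert-butylbiaryl phosphine speeds C–O bond formation enough to suppress this, and with O4 capped as its TBS ether no second hydroxyl can bind palladium. The two ortho substituents slow oxidative addition, but the tethered alkoxide and the weak, poorly soluble carbonate base (which also disfavours silyl migration) should keep the cyclisation ahead of side reactions.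

Step 11
Reactants: 16 (2S,4R)-4-[(tert-butyldimethylsilyl)oxy]-2-(2,2-dimethyl-2H-chromen-6-yl)-5,7-bis(methoxymethoxy)-6,8-bis(3-methylbut-2-en-1-yl)chromane (with its C4 epimer)
Product: 17 (2S,4R)-2-(2,2-dimethyl-2H-chromen-6-yl)-5,7-bis(methoxymethoxy)-6,8-bis(3-methylbut-2-en-1-yl)chroman-4-ol (with its C4 epimer)
Conditions: Bu4NF, THF, rt → 40 °C
Reagents that add atoms: none
Why: Fluoride-mediated desilylation, driven by the strong Si–F bond, frees the C4 hydroxyl without touching the MOM ethers, the alkenes or C2.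

Step 12
Reactants: 17 (2S,4R)-2-(2,2-dimethyl-2H-chromen-6-yl)-5,7-bis(methoxymethoxy)-6,8-bis(3-methylbut-2-en-1-yl)chroman-4-ol (with its C4 epimer)
Product: 18 (2S)-2-(2,2-dimethyl-2H-chromen-6-yl)-5,7-bis(methoxymethoxy)-6,8-bis(3-methylbut-2-en-1-yl)chroman-4-one
Conditions: Dess–Martin periodinane, NaHCO3, CH2Cl2, 0 °C → rt
Reagents that add atoms: none
Why: Dess–Martin oxidation of the secondary benzylic alcohol under bicarbonate buffering converts both C4 epimers into the one ketone and leaves C2, which is not alpha to the carbonyl, and the alkenes untouched.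

Step 13
Reactants: 18 (2S)-2-(2,2-dimethyl-2H-chromen-6-yl)-5,7-bis(methoxymethoxy)-6,8-bis(3-methylbut-2-en-1-yl)chroman-4-one
Product: 19 (2S)-2-(2,2-dimethyl-2H-chromen-6-yl)-5,7-dihydroxy-6,8-bis(3-methylbut-2-en-1-yl)chroman-4-one
Conditions: HCl (3 M aq), MeOH, 50 °C
Reagents that add atoms: none
Why: Acid-catalysed acetal cleavage (methanolysis of the two aryl MOM ethers) under mild heating should free O5 and O7 before the prenyl groups or the chromene react, and the 5-hydroxyflavanone is not expected to open and racemise under these acidic conditions.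

**Compound list**

1 | 2,4,6-trihydroxybenzaldehyde | O=Cc1c(O)cc(O)cc1O | starting material
2 | prenyl bromide (1-bromo-3-methylbut-2-ene) | CC(C)=CCBr | starting material
3 | 2,4,6-trihydroxy-3,5-bis(3-methylbut-2-en-1-yl)benzaldehyde | O=Cc1c(O)c(CC=C(C)C)c(O)c(CC=C(C)C)c1O | intermediate
4 | 2-hydroxy-4,6-bis(methoxymethoxy)-3,5-bis(3-methylbut-2-en-1-yl)benzaldehyde | O=Cc1c(O)c(CC=C(C)C)c(OCOC)c(CC=C(C)C)c1OCOC | intermediate
5 | 2-formyl-3,5-bis(methoxymethoxy)-4,6-bis(3-methylbut-2-en-1-yl)phenyl trifluoromethanesulfonate | O=Cc1c(OS(=O)(=O)C(F)(F)F)c(CC=C(C)C)c(OCOC)c(CC=C(C)C)c1OCOC | intermediate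
6 | 2-bromo-4,6-bis(methoxymethoxy)-3,5-bis(3-methylbut-2-en-1-yl)benzaldehyde | O=Cc1c(Br)c(CC=C(C)C)c(OCOC)c(CC=C(C)C)c1OCOC | intermediate
7 | 4-hydroxyacetophenone | CC(=O)c1ccc(O)cc1 | starting material
8 | 3-chloro-3-methylbut-1-yne | C#CC(C)(C)Cl | starting material
9 | 1-{4-[(2-methylbut-3-yn-2-yl)oxy]phenyl}ethan-1-one | CC(=O)c1ccc(OC(C)(C)C#C)cc1 | intermediate
10 | 1-[4-hydroxy-3-(3-methylbuta-1,2-dien-1-yl)phenyl]ethan-1-one | CC(=O)c1ccc(O)c(C=C=C(C)C)c1 | intermediate (not isolated)
11 | 1-(2,2-dimethyl-2H-chromen-6-yl)ethan-1-one | CC(=O)c1ccc2c(c1)C=CC(C)(C)O2 | intermediate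
12 | lithium 1-(2,2-dimethyl-2H-chromen-6-yl)ethen-1-olate | [Li]OC(=C)c1ccc2c(c1)C=CC(C)(C)O2 | intermediate (not isolated)
13 | rac-3-[2-bromo-4,6-bis(methoxymethoxy)-3,5-bis(3-methylbut-2-en-1-yl)phenyl]-1-(2,2-dimethyl-2H-chromen-6-yl)-3-hydroxypropan-1-one | CC(C)=CCc1c(OCOC)c(CC=C(C)C)c(Br)c(C(O)CC(=O)c2ccc3c(c2)C=CC(C)(C)O3)c1OCOC | intermediate
14 | rac-3-[2-bromo-4,6-bis(methoxymethoxy)-3,5-bis(3-methylbut-2-en-1-yl)phenyl]-3-[(tert-butyldimethylsilyl)oxy]-1-(2,2-dimethyl-2H-chromen-6-yl)propan-1-one | CC(C)=CCc1c(OCOC)c(CC=C(C)C)c(Br)c(C(O[Si](C)(C)C(C)(C)C)CC(=O)c2ccc3c(c2)C=CC(C)(C)O3)c1OCOC | intermediate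
15 | (1S,3R)-3-[2-bromo-4,6-bis(methoxymethoxy)-3,5-bis(3-methylbut-2-en-1-yl)phenyl]-3-[(tert-butyldimethylsilyl)oxy]-1-(2,2-dimethyl-2H-chromen-6-yl)propan-1-ol (C4 epimer drawn; the (1S,3S) epimer accompanies it) | CC(C)=CCc1c(OCOC)c(CC=C(C)C)c(Br)c([C@H](O[Si](C)(C)C(C)(C)C)C[C@H](O)c2ccc3c(c2)C=CC(C)(C)O3)c1OCOC | intermediate
16 | (2S,4R)-4-[(tert-butyldimethylsilyl)oxy]-2-(2,2-dimethyl-2H-chromen-6-yl)-5,7-bis(methoxymethoxy)-6,8-bis(3-methylbut-2-en-1-yl)chromane (C4 epimer drawn; the (2S,4S) epimer accompanies it) | CC(C)=CCc1c(OCOC)c(CC=C(C)C)c2c(c1OCOC)[C@H](O[Si](C)(C)C(C)(C)C)C[C@@H](c1ccc3c(c1)C=CC(C)(C)O3)O2 | intermediate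
17 | (2S,4R)-2-(2,2-dimethyl-2H-chromen-6-yl)-5,7-bis(methoxymethoxy)-6,8-bis(3-methylbut-2-en-1-yl)chroman-4-ol (C4 epimer drawn; the (2S,4S) epimer accompanies it) | CC(C)=CCc1c(OCOC)c(CC=C(C)C)c2c(c1OCOC)[C@H](O)C[C@@H](c1ccc3c(c1)C=CC(C)(C)O3)O2 | intermediate
18 | (2S)-2-(2,2-dimethyl-2H-chromen-6-yl)-5,7-bis(methoxymethoxy)-6,8-bis(3-methylbut-2-en-1-yl)chroman-4-one | CC(C)=CCc1c(OCOC)c(CC=C(C)C)c2c(c1OCOC)C(=O)C[C@@H](c1ccc3c(c1)C=CC(C)(C)O3)O2 | intermediate
19 | (2S)-2-(2,2-dimethyl-2H-chromen-6-yl)-5,7-dihydroxy-6,8-bis(3-methylbut-2-en-1-yl)chroman-4-one | CC(C)=CCc1c(O)c(CC=C(C)C)c2c(c1O)C(=O)C[C@@H](c1ccc3c(c1)C=CC(C)(C)O3)O2 | target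

**Step count and risks**

Total step count: 13. Longest linear sequence: 11 steps (steps 1–4 and 7–13).

1. Step 10 (key step). The palladium alkoxide may lose the β-hydride at C2 and reduce the C8a–Br bond instead of forming the ether, oxidative addition at the doubly flanked bromide may stall, or the silyl group may migrate from O4 to O2 under base. The fallback closes ring C through the other ether bond, O1–C2, by Mitsunobu cyclisation with inversion, and needs no aryl bromide. It sets out from triflate 5 and ketone 11. Lithium enolate 12 is added to 5 at −78 °C to give the racemic β-hydroxy ketone aryl triflate F1, which TBSOTf and 2,6-lutidine convert into the silyl ether F2. Reduction with the enantiomeric (S)-2-methyl-CBS-oxazaborolidine and catecholborane should give the (R)-carbinol aryl triflate F3. Et4NOH in aqueous dioxane at rt cleaves the sulfonate to the (R)-carbinol phenol F4. PPh3 and diisopropyl azodicarboxylate in THF at 0 °C then displace the activated C2 hydroxyl by the C8a phenol with inversion, and the route is rejoined at 16.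

2. Step 4. The exchange may stall at the crowded carbon, or the triflate may be lost reductively instead of being replaced by bromide. The fallback goes through a carbon–boron bond. It sets out from triflate 5: Miyaura borylation (Pd(OAc)2, SPhos, bis(pinacolato)diboron, KOAc, dioxane, 90 °C) gives the aryl pinacol boronate F5, and copper-mediated bromodeboronation with CuBr2 in MeOH/water at 70 °C returns to the route at 6.

3. Step 13. Under protic acid the liberated phenols may add to the neighbouring prenyl double bonds (chroman formation), and the chromene may hydrate. The fallback removes the MOM groups without protic acid. It sets out from 18: TMSOTf and 2,2'-bipyridyl in CH2Cl2 at 0 °C exchange both aryl MOM ethers for silyl ethers, giving the bis(trimethylsilyl) ether F6, which water hydrolyses during work-up to rejoin the route at 19.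

**Further compounds**

F1 | step 10 | rac-2-[3-(2,2-dimethyl-2H-chromen-6-yl)-1-hydroxy-3-oxopropyl]-3,5-bis(methoxymethoxy)-4,6-bis(3-methylbut-2-en-1-yl)phenyl trifluoromethanesulfonate | CC(C)=CCc1c(OCOC)c(CC=C(C)C)c(OS(=O)(=O)C(F)(F)F)c(C(O)CC(=O)c2ccc3c(c2)C=CC(C)(C)O3)c1OCOC
F2 | step 10 | rac-2-{1-[(tert-butyldimethylsilyl)oxy]-3-(2,2-dimethyl-2H-chromen-6-yl)-3-oxopropyl}-3,5-bis(methoxymethoxy)-4,6-bis(3-methylbut-2-en-1-yl)phenyl trifluoromethanesulfonate | CC(C)=CCc1c(OCOC)c(CC=C(C)C)c(OS(=O)(=O)C(F)(F)F)c(C(O[Si](C)(C)C(C)(C)C)CC(=O)c2ccc3c(c2)C=CC(C)(C)O3)c1OCOC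
F3 | step 10 | 2-[(1R,3R)-1-[(tert-butyldimethylsilyl)oxy]-3-(2,2-dimethyl-2H-chromen-6-yl)-3-hydroxypropyl]-3,5-bis(methoxymethoxy)-4,6-bis(3-methylbut-2-en-1-yl)phenyl trifluoromethanesulfonate (silyloxy-carbon epimer drawn) | CC(C)=CCc1c(OCOC)c(CC=C(C)C)c(OS(=O)(=O)C(F)(F)F)c([C@H](O[Si](C)(C)C(C)(C)C)C[C@@H](O)c2ccc3c(c2)C=CC(C)(C)O3)c1OCOC
F4 | step 10 | 2-[(1R,3R)-1-[(tert-butyldimethylsilyl)oxy]-3-(2,2-dimethyl-2H-chromen-6-yl)-3-hydroxypropyl]-3,5-bis(methoxymethoxy)-4,6-bis(3-methylbut-2-en-1-yl)phenol (silyloxy-carbon epimer drawn) | CC(C)=CCc1c(OCOC)c(CC=C(C)C)c(O)c([C@H](O[Si](C)(C)C(C)(C)C)C[C@@H](O)c2ccc3c(c2)C=CC(C)(C)O3)c1OCOC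
F5 | step 4 | 4,6-bis(methoxymethoxy)-3,5-bis(3-methylbut-2-en-1-yl)-2-(4,4,5,5-tetramethyl-1,3,2-dioxaborolan-2-yl)benzaldehyde | O=Cc1c(B2OC(C)(C)C(C)(C)O2)c(CC=C(C)C)c(OCOC)c(CC=C(C)C)c1OCOC
F6 | step 13 | (2S)-2-(2,2-dimethyl-2H-chromen-6-yl)-6,8-bis(3-methylbut-2-en-1-yl)-5,7-bis[(trimethylsilyl)oxy]chroman-4-one | CC(C)=CCc1c(O[Si](C)(C)C)c(CC=C(C)C)c2c(c1O[Si](C)(C)C)C(=O)C[C@@H](c1ccc3c(c1)C=CC(C)(C)O3)O2
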